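**Retrosynthetic overview**
- The acid comes from a C1 primary alcohol in the last step; the C8 ethyl group comes from a Negishi coupling on a (Z)-vinyl iodide.
- Key late coupling: Z-selective α-iodo Wittig reaction between the 1,2-dioxane carbaldehyde (C1–C7, eleven skeletal carbons) and the C8–C14 phosphonium salt (nine carbons).
- The only ring, the 1,2-dioxane, is closed before the coupling: H2O2 opens a C6 epoxide with inversion, then the C6 peroxide displaces a C3 mesylate with inversion.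
- Acyclic core: anti pentenylboration (C3, C4), ozonolysis/Wittig, Sharpless epoxidation (C6), hydride opening, epoxide transposition.
- Side chain: catalytic asymmetric ethylation of (2E)-pent-2-enal, then Johnson–Claisen chirality transfer (C10 and the 11E alkene).

Assumption: carbons are labelled C1–C14 along the main chain of the target (C1 = carboxyl carbon, peroxide between C3 and C6); both peroxide-forming displacements (at C6 and at C3) are taken to proceed with clean inversion.

**Step 1**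
Reactants: 1 but-1-yne
Product: 2 2-[(1E)-but-1-en-1-yl]-4,4,5,5-tetramethyl-1,3,2-dioxaborolane
Conditions: pinacolborane (1.05 equiv), Cp2Zr(H)Cl (5 mol %), CH2Cl2, 25 °C, sealed vessel
Reagents that add atoms: pinacolborane, [H]B1OC(C)(C)C(C)(C)O1
Why: Zirconocene-catalysed hydroboration adds H–B syn across the terminal alkyne with boron on the terminal carbon, so only the (E)-alkenylboronate forms.

**Step 2**
Reactants: 2 2-[(1E)-but-1-en-1-yl]-4,4,5,5-tetramethyl-1,3,2-dioxaborolane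
Product: 3 4,4,5,5-tetramethyl-2-[(2E)-pent-2-en-1-yl]-1,3,2-dioxaborolane
Conditions: BrCH2Cl (1.3 equiv), n-BuLi (1.2 equiv), THF, −78 °C → rt
Reagents that add atoms: bromochloromethane, ClCBr
Why: Matteson homologation, in which chloromethyllithium adds to boron and the alkenyl group migrates with loss of chloride, inserts CH2 and leaves the E double bond untouched.

**Step 3**
Reactants: 4 propane-1,3-diol
Product: 5 3-[(tert-butyldiphenylsilyl)oxy]propan-1-ol
Conditions: NaH (1.0 equiv), THF, 0 °C → rt; then t-BuPh2SiCl (1.0 equiv)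
Reagents that add atoms: tert-butyl(chloro)diphenylsilane, CC(C)(C)[Si](Cl)(c1ccccc1)c1ccccc1
Why: Monosilylation of the symmetrical diol through its sparingly soluble monosodium alkoxide (Williamson-type O-silylation) gives the mono-ether selectively.

**Step 4**
Reactants: 5 3-[(tert-butyldiphenylsilyl)oxy]propan-1-ol
Product: 6 3-[(tert-butyldiphenylsilyl)oxy]propanal
Conditions: 2,2,6,6-tetramethylpiperidin-1-oxyl (TEMPO, 10 mol %), PhI(OAc)2 (1.1 equiv), CH2Cl2, rt
Reagents that add atoms: none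
Why: Nitroxyl-catalysed oxidation with PhI(OAc)2 as terminal oxidant stops at the aldehyde in dry CH2Cl2.

**Step 5**
Reactants: 6 3-[(tert-butyldiphenylsilyl)oxy]propanal; 3 4,4,5,5-tetramethyl-2-[(2E)-pent-2-en-1-yl]-1,3,2-dioxaborolane
Product: 7 (3R,4S)-1-[(tert-butyldiphenylsilyl)oxy]-4-ethylhex-5-en-3-ol
Conditions: (S)-3,3′-bis(2,4,6-triisopropylphenyl)-1,1′-binaphthalene-2,2′-diyl hydrogen phosphate [(S)-TRIP, 5 mol %], 4 Å molecular sieves, toluene, −30 °C; aq NaHCO3 work-up
Reagents that add atoms: none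
Why: Chiral phosphoric acid-catalysed allylboration through a closed chair transition state, in which the E boronate gives the 3,4-anti product and the (S) acid directs attack to the Si face of the aldehyde, sets C3 (R) and C4 (S); any minor enantiomer becomes a separable diastereomer after the reagent-controlled epoxidation of step 10.

**Step 6**
Reactants: 8 methyl 2-bromobutanoate (racemic)
Product: 9 (1-methoxy-1-oxobutan-2-yl)triphenylphosphonium bromide
Conditions: PPh3 (1.0 equiv), toluene, 90 °C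
Reagents that add atoms: triphenylphosphine, c1ccc(cc1)P(c1ccccc1)c1ccccc1
Why: SN2 quaternisation of triphenylphosphine by the α-bromo ester.

**Step 7**
Reactants: 9 (1-methoxy-1-oxobutan-2-yl)triphenylphosphonium bromide
Product: 10 methyl 2-(triphenyl-λ5-phosphanylidene)butanoate
Conditions: NaOH (1 M aq), CH2Cl2, rt
Reagents that add atoms: none
Why: Deprotonation of the acidic α-CH of the phosphonium salt gives the isolable ester-stabilised ylide.

**Step 8**
Reactants: 7 (3R,4S)-1-[(tert-butyldiphenylsilyl)oxy]-4-ethylhex-5-en-3-ol; 10 methyl 2-(triphenyl-λ5-phosphanylidene)butanoate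
Product: 12 methyl (2E,4S,5R)-7-[(tert-butyldiphenylsilyl)oxy]-2,4-diethyl-5-hydroxyhept-2-enoate, via hydroxy aldehyde 11 (not isolated)
Conditions: O3, CH2Cl2, −78 °C; PPh3 (1.1 equiv), −78 °C → rt; then 10 (2.5 equiv), 40 °C
Reagents that add atoms: none
Why: Ozonolysis of the terminal alkene followed in the same flask by a Wittig reaction of the stabilised ylide gives the (E)-trisubstituted enoate (ester trans to C4) and, because the medium stays neutral, does not epimerise C4.

**Step 9**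
Reactants: 12 methyl (2E,4S,5R)-7-[(tert-butyldiphenylsilyl)oxy]-2,4-diethyl-5-hydroxyhept-2-enoate
Product: 13 (2E,4S,5R)-7-[(tert-butyldiphenylsilyl)oxy]-2,4-diethylhept-2-ene-1,5-diol
Conditions: i-Bu2AlH (3.5 equiv), CH2Cl2, −78 → −20 °C; KNaC4H4O6 (aq) work-up
Reagents that add atoms: none
Why: 1,2-Reduction of the conjugated ester by the aluminium hydride gives the allylic alcohol needed to direct the epoxidation.

**Step 10**
Reactants: 13 (2E,4S,5R)-7-[(tert-butyldiphenylsilyl)oxy]-2,4-diethylhept-2-ene-1,5-diol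
Product: 14 [(2S,3S)-3-[(3R,4R)-6-[(tert-butyldiphenylsilyl)oxy]-4-hydroxyhexan-3-yl]-2-ethyloxiran-2-yl]methanol
Conditions: Ti(OiPr)4 (20 mol %), diethyl (2R,3R)-tartrate (24 mol %), t-BuOOH (2 equiv), 4 Å molecular sieves, CH2Cl2, −25 °C
Reagents that add atoms: tert-butyl hydroperoxide, CC(C)(C)OO
Why: Sharpless asymmetric epoxidation, in which the titanium tartrate binds the primary allylic alcohol and the (2R,3R)-tartrate delivers oxygen to the face that gives the (2S,3S)-epoxy alcohol, fixes the C6–O stereocentre under reagent control (the homoallylic secondary hydroxyl reacts far more slowly).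

**Step 11**
Reactants: 14 [(2S,3S)-3-[(3R,4R)-6-[(tert-butyldiphenylsilyl)oxy]-4-hydroxyhexan-3-yl]-2-ethyloxiran-2-yl]methanol
Product: 15 (2R,4S,5R)-7-[(tert-butyldiphenylsilyl)oxy]-2,4-diethylheptane-1,2,5-triol
Conditions: LiAlH4 (3 equiv), THF, 0 °C → rt
Reagents that add atoms: none
Why: SN2 hydride opening of the 2,3-epoxy alcohol occurs at the secondary carbon C5 because C6 is fully substituted, so the C6–O bond and its configuration are kept.

**Step 12**
Reactants: 15 (2R,4S,5R)-7-[(tert-butyldiphenylsilyl)oxy]-2,4-diethylheptane-1,2,5-triol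
Product: 16 (2R,4S,5R)-7-[(tert-butyldiphenylsilyl)oxy]-2,4-diethyl-2-hydroxyheptane-1,5-diyl dimethanesulfonate
Conditions: MsCl (2.3 equiv), Et3N (3 equiv), CH2Cl2, −30 → 0 °C
Reagents that add atoms: methanesulfonyl chloride, CS(=O)(=O)Cl
Why: O-sulfonylation of the primary and the secondary hydroxyl leaves the hindered tertiary C6 hydroxyl free and does not touch the C3 configuration (only an O–S bond is formed).

**Step 13**
Reactants: 16 (2R,4S,5R)-7-[(tert-butyldiphenylsilyl)oxy]-2,4-diethyl-2-hydroxyheptane-1,5-diyl dimethanesulfonate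
Product: 17 (3R,4S)-1-[(tert-butyldiphenylsilyl)oxy]-4-{[(2R)-2-ethyloxiran-2-yl]methyl}hexan-3-yl methanesulfonate
Conditions: K2CO3 (1.5 equiv), MeOH, 0 °C
Reagents that add atoms: none
Why: Intramolecular Williamson etherification (3-exo-tet), in which the tertiary alkoxide displaces the adjacent primary mesylate much faster than the hindered secondary C3 mesylate, gives the 2,2-disubstituted epoxide with C6 unchanged.

**Step 14**
Reactants: 17 (3R,4S)-1-[(tert-butyldiphenylsilyl)oxy]-4-{[(2R)-2-ethyloxiran-2-yl]methyl}hexan-3-yl methanesulfonate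
Product: 19 [(3S,5S,6S)-6-{2-[(tert-butyldiphenylsilyl)oxy]ethyl}-3,5-diethyl-1,2-dioxan-3-yl]methanol, via hydroperoxide 18 (not isolated)
Conditions: H2O2 (anhydrous, in Et2O, 10 equiv), H3PMo12O40 (5 mol %), rt; aqueous wash, cold concentration; then KOt-Bu (1.1 equiv), 18-crown-6, toluene, 0 °C → rt
Reagents that add atoms: hydrogen peroxide, OO
Why: Molybdenum-catalysed perhydrolysis opens the epoxide at the tertiary carbon with inversion (C6 becomes S), and the peroxide anion then displaces the C3 mesylate in a 6-exo-tet SN2 alkylation with inversion (C3 becomes S), closing the 1,2-dioxane with the C3 and C4 substituents cis as in the target.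

**Step 15**
Reactants: 19 [(3S,5S,6S)-6-{2-[(tert-butyldiphenylsilyl)oxy]ethyl}-3,5-diethyl-1,2-dioxan-3-yl]methanol
Product: 20 (3S,5S,6S)-6-{2-[(tert-butyldiphenylsilyl)oxy]ethyl}-3,5-diethyl-1,2-dioxane-3-carbaldehyde
Conditions: Dess–Martin periodinane (1.5 equiv), CH2Cl2, 0 °C → rt
Reagents that add atoms: none
Why: Dess–Martin oxidation of the neopentyl primary alcohol under neutral conditions gives an aldehyde with no α-hydrogen, so C6 cannot epimerise.

**Step 16**
Reactants: 21 (2E)-pent-2-enal; 22 diethylzinc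
Product: 23 (3R,4E)-hept-4-en-3-ol
Conditions: (2R)-3-exo-morpholinoisoborneol [(+)-MIB, 4 mol %], hexane/toluene, 0 °C; aq NH4Cl
Reagents that add atoms: none
Why: Amino alcohol-catalysed enantioselective 1,2-addition of diethylzinc delivers ethyl to the Re face of the enal with the (+)-ligand and gives the (R) allylic alcohol.

**Step 17**
Reactants: 23 (3R,4E)-hept-4-en-3-ol; 24 trimethyl orthoacetate
Product: 25 methyl (3R,4E)-3-ethylhept-4-enoate
Conditions: 24 (6 equiv), EtCO2H (5 mol %), 110 °C, MeOH distilled off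
Reagents that add atoms: none
Why: Johnson–Claisen (orthoester) rearrangement through a chair transition state with the carbinol ethyl group equatorial transfers the carbinol chirality to C10 (R) and gives the E double bond.

**Step 18**
Reactants: 25 methyl (3R,4E)-3-ethylhept-4-enoate
Product: 26 (3R,4E)-3-ethylhept-4-en-1-ol
Conditions: LiAlH4, Et2O, 0 °C
Reagents that add atoms: none
Why: Hydride reduction of the ester to the primary alcohol does not involve the stereocentre.

**Step 19**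
Reactants: 26 (3R,4E)-3-ethylhept-4-en-1-ol
Product: 27 (3E,5R)-5-ethyl-7-iodohept-3-ene
Conditions: I2, PPh3, imidazole, CH2Cl2, 0 °C → rt
Reagents that add atoms: iodine, [I][I]
Why: Appel-type iodination, an SN2 displacement of the phosphonium-activated primary oxygen by iodide.

**Step 20**
Reactants: 27 (3E,5R)-5-ethyl-7-iodohept-3-ene
Product: 28 [(3R,4E)-3-ethylhept-4-en-1-yl]triphenylphosphonium iodide
Conditions: PPh3, MeCN, 80 °C
Reagents that add atoms: triphenylphosphine, c1ccc(cc1)P(c1ccccc1)c1ccccc1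
Why: SN2 quaternisation of triphenylphosphine by the primary iodide.

**Step 21**
Reactants: 28 [(3R,4E)-3-ethylhept-4-en-1-yl]triphenylphosphonium iodide; 20 (3S,5S,6S)-6-{2-[(tert-butyldiphenylsilyl)oxy]ethyl}-3,5-diethyl-1,2-dioxane-3-carbaldehyde
Product: 32 tert-butyl{2-[(3S,4S,6S)-4,6-diethyl-6-[(1Z,4R,5E)-4-ethyl-2-iodoocta-1,5-dien-1-yl]-1,2-dioxan-3-yl]ethoxy}diphenylsilane, via phosphonium ylide 29 (not isolated), via iodophosphonium iodide 30 (not isolated), via iodo ylide 31 (not isolated)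
Conditions: 28 (2.5 equiv), n-BuLi, THF, 0 °C; I2, −78 °C; NaN(SiMe3)2, −20 °C; then 20, −78 → −20 °C
Reagents that add atoms: iodine, [I][I]
Why: Stork–Zhao-type α-iodo Wittig olefination, in which the non-stabilised iodo ylide adds to the hindered aldehyde under kinetic control, gives the (Z)-iodoalkene (iodine cis to the ring, chain trans), joining the two fragments and fixing the C7=C8 geometry.

**Step 22**
Reactants: 32 tert-butyl{2-[(3S,4S,6S)-4,6-diethyl-6-[(1Z,4R,5E)-4-ethyl-2-iodoocta-1,5-dien-1-yl]-1,2-dioxan-3-yl]ethoxy}diphenylsilane; 22 diethylzinc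
Product: 33 tert-butyl{2-[(3S,4S,6S)-6-[(1E,4R,5E)-2,4-diethylocta-1,5-dien-1-yl]-4,6-diethyl-1,2-dioxan-3-yl]ethoxy}diphenylsilane
Conditions: Et2Zn (1.5 equiv), Pd(P(t-Bu)3)2 (5 mol %), THF, 0 °C → rt
Reagents that add atoms: none
Why: Negishi cross-coupling (oxidative addition, transmetalation, reductive elimination at palladium) replaces iodine by ethyl with retention of alkene geometry and gives the 7E alkene.

**Step 23**
Reactants: 33 tert-butyl{2-[(3S,4S,6S)-6-[(1E,4R,5E)-2,4-diethylocta-1,5-dien-1-yl]-4,6-diethyl-1,2-dioxan-3-yl]ethoxy}diphenylsilane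
Product: 34 2-[(3S,4S,6S)-6-[(1E,4R,5E)-2,4-diethylocta-1,5-dien-1-yl]-4,6-diethyl-1,2-dioxan-3-yl]ethan-1-ol
Conditions: Bu4NF (2 equiv), AcOH (2 equiv), THF, 0 °C → rt
Reagents that add atoms: none
Why: Fluoride-induced cleavage of the Si–O bond, buffered with acetic acid so that the peroxide is not exposed to base.

**Step 24**
Reactants: 34 2-[(3S,4S,6S)-6-[(1E,4R,5E)-2,4-diethylocta-1,5-dien-1-yl]-4,6-diethyl-1,2-dioxan-3-yl]ethan-1-ol
Product: 35 2-[(3S,4S,6S)-6-[(1E,4R,5E)-2,4-diethylocta-1,5-dien-1-yl]-4,6-diethyl-1,2-dioxan-3-yl]acetic acid (CNP0398571.8)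
Conditions: TEMPO (20 mol %), PhI(OAc)2 (2.5 equiv), MeCN/H2O (1:1), rt
Reagents that add atoms: water, O
Why: TEMPO-catalysed oxidation in aqueous acetonitrile converts the primary alcohol directly into the carboxylic acid without touching the alkenes or the peroxide.

**Compound list**
1 | but-1-yne | CCC#C | starting material
2 | 2-[(1E)-but-1-en-1-yl]-4,4,5,5-tetramethyl-1,3,2-dioxaborolane | CC/C=C/B1OC(C)(C)C(C)(C)O1 | intermediate
3 | 4,4,5,5-tetramethyl-2-[(2E)-pent-2-en-1-yl]-1,3,2-dioxaborolane | CC/C=C/CB1OC(C)(C)C(C)(C)O1 | intermediate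
4 | propane-1,3-diol | OCCCO | starting material
5 | 3-[(tert-butyldiphenylsilyl)oxy]propan-1-ol | OCCCO[Si](c1ccccc1)(c1ccccc1)C(C)(C)C | intermediate
6 | 3-[(tert-butyldiphenylsilyl)oxy]propanal | O=CCCO[Si](c1ccccc1)(c1ccccc1)C(C)(C)C | intermediate
7 | (3R,4S)-1-[(tert-butyldiphenylsilyl)oxy]-4-ethylhex-5-en-3-ol | C=C[C@H](CC)[C@H](O)CCO[Si](c1ccccc1)(c1ccccc1)C(C)(C)C | intermediate
8 | methyl 2-bromobutanoate (racemic) | CCC(Br)C(=O)OC | starting material
9 | (1-methoxy-1-oxobutan-2-yl)triphenylphosphonium bromide | CCC(C(=O)OC)[P+](c1ccccc1)(c1ccccc1)c1ccccc1.[Br-] | intermediate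
10 | methyl 2-(triphenyl-λ5-phosphanylidene)butanoate | CCC(C(=O)OC)=P(c1ccccc1)(c1ccccc1)c1ccccc1 | intermediate
11 | (2R,3R)-5-[(tert-butyldiphenylsilyl)oxy]-2-ethyl-3-hydroxypentanal (formed in the flask) | O=C[C@H](CC)[C@H](O)CCO[Si](c1ccccc1)(c1ccccc1)C(C)(C)C | intermediate
12 | methyl (2E,4S,5R)-7-[(tert-butyldiphenylsilyl)oxy]-2,4-diethyl-5-hydroxyhept-2-enoate | COC(=O)/C(CC)=C/[C@H](CC)[C@H](O)CCO[Si](c1ccccc1)(c1ccccc1)C(C)(C)C | intermediate
13 | (2E,4S,5R)-7-[(tert-butyldiphenylsilyl)oxy]-2,4-diethylhept-2-ene-1,5-diol | OC/C(CC)=C/[C@H](CC)[C@H](O)CCO[Si](c1ccccc1)(c1ccccc1)C(C)(C)C | intermediate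
14 | [(2S,3S)-3-[(3R,4R)-6-[(tert-butyldiphenylsilyl)oxy]-4-hydroxyhexan-3-yl]-2-ethyloxiran-2-yl]methanol | OC[C@]1(CC)O[C@H]1[C@H](CC)[C@H](O)CCO[Si](c1ccccc1)(c1ccccc1)C(C)(C)C | intermediate
15 | (2R,4S,5R)-7-[(tert-butyldiphenylsilyl)oxy]-2,4-diethylheptane-1,2,5-triol | OC[C@@](O)(CC)C[C@H](CC)[C@H](O)CCO[Si](c1ccccc1)(c1ccccc1)C(C)(C)C | intermediate
16 | (2R,4S,5R)-7-[(tert-butyldiphenylsilyl)oxy]-2,4-diethyl-2-hydroxyheptane-1,5-diyl dimethanesulfonate | CS(=O)(=O)OC[C@@](O)(CC)C[C@H](CC)[C@H](OS(C)(=O)=O)CCO[Si](c1ccccc1)(c1ccccc1)C(C)(C)C | intermediate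
17 | (3R,4S)-1-[(tert-butyldiphenylsilyl)oxy]-4-{[(2R)-2-ethyloxiran-2-yl]methyl}hexan-3-yl methanesulfonate | C1O[C@]1(CC)C[C@H](CC)[C@H](OS(C)(=O)=O)CCO[Si](c1ccccc1)(c1ccccc1)C(C)(C)C | intermediate
18 | (2S,4S,5R)-7-[(tert-butyldiphenylsilyl)oxy]-2,4-diethyl-2-hydroperoxy-1-hydroxyheptan-5-yl methanesulfonate (formed in the flask) | OC[C@](OO)(CC)C[C@H](CC)[C@H](OS(C)(=O)=O)CCO[Si](c1ccccc1)(c1ccccc1)C(C)(C)C | intermediate
19 | [(3S,5S,6S)-6-{2-[(tert-butyldiphenylsilyl)oxy]ethyl}-3,5-diethyl-1,2-dioxan-3-yl]methanol | OC[C@]1(CC)C[C@H](CC)[C@H](CCO[Si](c2ccccc2)(c2ccccc2)C(C)(C)C)OO1 | intermediate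
20 | (3S,5S,6S)-6-{2-[(tert-butyldiphenylsilyl)oxy]ethyl}-3,5-diethyl-1,2-dioxane-3-carbaldehyde | O=C[C@]1(CC)C[C@H](CC)[C@H](CCO[Si](c2ccccc2)(c2ccccc2)C(C)(C)C)OO1 | intermediate
21 | (2E)-pent-2-enal | CC/C=C/C=O | starting material
22 | diethylzinc | CC[Zn]CC | starting material
23 | (3R,4E)-hept-4-en-3-ol | CC/C=C/[C@H](O)CC | intermediate
24 | trimethyl orthoacetate (1,1,1-trimethoxyethane) | CC(OC)(OC)OC | starting material
25 | methyl (3R,4E)-3-ethylhept-4-enoate | CC/C=C/[C@H](CC)CC(=O)OC | intermediate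
26 | (3R,4E)-3-ethylhept-4-en-1-ol | CC/C=C/[C@H](CC)CCO | intermediate
27 | (3E,5R)-5-ethyl-7-iodohept-3-ene | CC/C=C/[C@H](CC)CCI | intermediate
28 | [(3R,4E)-3-ethylhept-4-en-1-yl]triphenylphosphonium iodide | CC/C=C/[C@H](CC)CC[P+](c1ccccc1)(c1ccccc1)c1ccccc1.[I-] | intermediate
29 | [(3R,4E)-3-ethylhept-4-en-1-ylidene]triphenyl-λ5-phosphane (formed in the flask) | CC/C=C/[C@H](CC)CC=P(c1ccccc1)(c1ccccc1)c1ccccc1 | intermediate
30 | [(3R,4E)-3-ethyl-1-iodohept-4-en-1-yl]triphenylphosphonium iodide (both C1 epimers; formed in the flask) | CC/C=C/[C@H](CC)CC(I)[P+](c1ccccc1)(c1ccccc1)c1ccccc1.[I-] | intermediate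
31 | [(3R,4E)-3-ethyl-1-iodohept-4-en-1-ylidene]triphenyl-λ5-phosphane (formed in the flask) | CC/C=C/[C@H](CC)CC(I)=P(c1ccccc1)(c1ccccc1)c1ccccc1 | intermediate
32 | tert-butyl{2-[(3S,4S,6S)-4,6-diethyl-6-[(1Z,4R,5E)-4-ethyl-2-iodoocta-1,5-dien-1-yl]-1,2-dioxan-3-yl]ethoxy}diphenylsilane | CC/C=C/[C@H](CC)C/C(I)=C/[C@]1(CC)C[C@H](CC)[C@H](CCO[Si](c2ccccc2)(c2ccccc2)C(C)(C)C)OO1 | intermediate
33 | tert-butyl{2-[(3S,4S,6S)-6-[(1E,4R,5E)-2,4-diethylocta-1,5-dien-1-yl]-4,6-diethyl-1,2-dioxan-3-yl]ethoxy}diphenylsilane | CC/C=C/[C@H](CC)C/C(CC)=C/[C@]1(CC)C[C@H](CC)[C@H](CCO[Si](c2ccccc2)(c2ccccc2)C(C)(C)C)OO1 | intermediate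
34 | 2-[(3S,4S,6S)-6-[(1E,4R,5E)-2,4-diethylocta-1,5-dien-1-yl]-4,6-diethyl-1,2-dioxan-3-yl]ethan-1-ol | CC/C=C/[C@H](CC)C/C(CC)=C/[C@]1(CC)C[C@H](CC)[C@H](CCO)OO1 | intermediate
35 | 2-[(3S,4S,6S)-6-[(1E,4R,5E)-2,4-diethylocta-1,5-dien-1-yl]-4,6-diethyl-1,2-dioxan-3-yl]acetic acid (CNP0398571.8) | CC/C=C/[C@H](CC)C/C(=C/[C@]1(CC)C[C@H](CC)[C@H](CC(=O)O)OO1)CC | target

**Totals**
Total step count: 24. Longest linear sequence: 15 steps (steps 3, 4, 5, 8, 9, 10, 11, 12, 13, 14, 15, 21, 22, 23, 24; the path from 1 through steps 1 and 2 is equally long).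

**Three steps most likely to fail**

Step 14 (perhydrolysis and ring closure). The opening of the 2,2-disubstituted epoxide by H2O2 must occur at the tertiary carbon with clean inversion, and the hindered secondary mesylate must then be displaced by the peroxide anion rather than eliminated. The fallback sets out from 13 and comes back at 19. The primary allylic hydroxyl of 13 is acetylated selectively (AcCl, 2,4,6-collidine, −78 °C) to give allylic acetate F1, and the C3 hydroxyl is mesylated to give acetate mesylate F2. Mukaiyama–Isayama hydroperoxysilylation (bis(2,2,6,6-tetramethylheptane-3,5-dionato)cobalt, Co(C11H19O2)2, divalent cobalt, catalytic; O2; Et3SiH) places the peroxide on C6 through the tertiary radical and gives triethylsilyl peroxide F3 as both C6 epimers. K2CO3 in MeOH removes the acetate and the silyl group to give hydroperoxide 18 together with epimeric hydroperoxide F4, and KOt-Bu/18-crown-6 closes the ring as in step 14 to give 19 and epimeric dioxane F5, which are separated by chromatography. This route gives up stereocontrol at C6 in exchange for a peroxidation that does not depend on the epoxide opening.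

Step 21 (α-iodo Wittig coupling). The α-iodo ylide is a weak nucleophile and the aldehyde is neopentyl-like, so conversion and Z selectivity may be poor. The fallback sets out from 28 and comes back at 33, bypassing 32 and step 22. The ylide from 28 (n-BuLi) is alkylated with iodoethane to give secondary phosphonium iodide F6; KN(SiMe3)2 converts it into disubstituted ylide F7, which reacts with 20 in a plain Wittig reaction. This gives 33 together with 7Z isomer F8 in roughly equal amounts, and the two are separated on AgNO3-impregnated silica.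

Step 5 (catalytic pentenylboration). The phosphoric acid catalyst may give only moderate enantioselectivity with this unbranched aliphatic aldehyde. The fallback sets out from 6 and comes back at 7 and relies on a stoichiometric chiral boronate instead of a chiral catalyst. (2E)-Pent-2-ene is metalated (n-BuLi, KOt-Bu, THF, −50 °C), trapped with B(OiPr)3 and esterified with diisopropyl (2R,3R)-tartrate to give tartrate pentenylboronate F9, which adds to 6 in toluene at −78 °C (4 Å molecular sieves) on the Si face through the same chair transition state and gives 7.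

**Further compounds**
F1 | step 14 | (2E,4S,5R)-7-[(tert-butyldiphenylsilyl)oxy]-2,4-diethyl-5-hydroxyhept-2-en-1-yl acetate | CC(=O)OC/C(CC)=C/[C@H](CC)[C@H](O)CCO[Si](c1ccccc1)(c1ccccc1)C(C)(C)C
F2 | step 14 | (2E,4S,5R)-7-[(tert-butyldiphenylsilyl)oxy]-2,4-diethyl-5-[(methanesulfonyl)oxy]hept-2-en-1-yl acetate | CC(=O)OC/C(CC)=C/[C@H](CC)[C@H](OS(C)(=O)=O)CCO[Si](c1ccccc1)(c1ccccc1)C(C)(C)C
F3 | step 14 | (4S,5R)-7-[(tert-butyldiphenylsilyl)oxy]-2,4-diethyl-5-[(methanesulfonyl)oxy]-2-[(triethylsilyl)peroxy]heptyl acetate (both C2 epimers) | CC(=O)OCC(CC)(OO[Si](CC)(CC)CC)C[C@H](CC)[C@H](OS(C)(=O)=O)CCO[Si](c1ccccc1)(c1ccccc1)C(C)(C)C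
F4 | step 14 | (2R,4S,5R)-7-[(tert-butyldiphenylsilyl)oxy]-2,4-diethyl-2-hydroperoxy-1-hydroxyheptan-5-yl methanesulfonate | OC[C@@](OO)(CC)C[C@H](CC)[C@H](OS(C)(=O)=O)CCO[Si](c1ccccc1)(c1ccccc1)C(C)(C)C
F5 | step 14 | [(3R,5S,6S)-6-{2-[(tert-butyldiphenylsilyl)oxy]ethyl}-3,5-diethyl-1,2-dioxan-3-yl]methanol | OC[C@@]1(CC)C[C@H](CC)[C@H](CCO[Si](c2ccccc2)(c2ccccc2)C(C)(C)C)OO1
F6 | step 21 | [(5R,6E)-5-ethylnon-6-en-3-yl]triphenylphosphonium iodide (both C3 epimers) | CC/C=C/[C@H](CC)CC(CC)[P+](c1ccccc1)(c1ccccc1)c1ccccc1.[I-]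
F7 | step 21 | [(5R,6E)-5-ethylnon-6-en-3-ylidene]triphenyl-λ5-phosphane | CC/C=C/[C@H](CC)CC(CC)=P(c1ccccc1)(c1ccccc1)c1ccccc1
F8 | step 21 | tert-butyl{2-[(3S,4S,6S)-6-[(1Z,4R,5E)-2,4-diethylocta-1,5-dien-1-yl]-4,6-diethyl-1,2-dioxan-3-yl]ethoxy}diphenylsilane | CC/C=C/[C@H](CC)C/C(CC)=C\[C@]1(CC)C[C@H](CC)[C@H](CCO[Si](c2ccccc2)(c2ccccc2)C(C)(C)C)OO1
F9 | step 5 | diisopropyl (4R,5R)-2-[(2E)-pent-2-en-1-yl]-1,3,2-dioxaborolane-4,5-dicarboxylate | CC/C=C/CB1O[C@@H](C(=O)OC(C)C)[C@H](C(=O)OC(C)C)O1
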